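**Retrosynthetic overview**
1. Target ⇐ C11 acetylation, C7 desilylation and C15 epimerization ⇐ Baeyer–Villiger insertion of one oxygen between C16 and C3 of a ring B cyclohexanone ⇐ oxonane by ring-closing metathesis (C6=C7), epoxidation and methoxide opening.
2. Ring B ketone ⇐ C3 quaternization (β-keto ester dianion alkylation) and C9 C-allylation of a tricyclic lactol ⇐ one-pot Michael–aldol (3+3) annulation of the lactol-masked ring A enal 10 with methyl 3-oxopentanoate, forming C14–C15 and C2–C3.
3. Enabling feature: the lactone ring C3–O–C16(=O)–C15–C14–C1–C2 is a cyclohexanone (C3–C16–C15–C14–C1–C2) plus one oxygen. The C16 carbonyl makes its two flanking carbons C15 and C3 nucleophilic, and C14 (β-carbon of the ring A enal C1=C14) and C2 (aldehyde carbon) are the matching 1,3-dielectrophile.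
4. Ring A ⇐ base-induced opening of the oxygen bridge of the 2-methylfuran/maleic anhydride adduct, resolved by alkaloid-catalysed methanolysis.
5. Ring order: A (from the oxanorbornane) → B (key step) → tetrahydrofuran (lactol, C9 allylation) → nine-membered oxonane (metathesis) → seven-membered lactone (oxygen insertion).

Key step: step 8

**Remarks and assumptions**
- Numbering: locants are those of the target drawn as a cladiellane lactone. C1/C10 are the ring-fusion carbons of the hexahydroisobenzofuran, C2/C9 its ether carbons, C3 the carbon bearing the lactone oxygen, C4–C8 the oxonane chain (C6 OMe, C7 Me/OH), C11 the acetoxy carbon, C14 the ring carbon bearing C15, C15 the lactone α-carbon (methyl C17), C16 the lactone carbonyl. Ring A = C1, C10–C14; ring B = C1–C2–C3–C16–C15–C14. In this numbering the target is (1S,2S,3S,6R,7R,9S,10R,11R,14R,15R).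
- Compounds 3 and 4 are racemic; their SMILES show the enantiomer carried on after step 3.
- Assumption: the cinchona catalyst in step 3 is the pseudoenantiomer that delivers the drawn hemiester 5; the sense is taken by analogy with alkaloid-mediated methanolysis of the parent meso anhydride.
- Assumption: reagents reach the C6=C7 alkene of 19 from its peripheral face, the one turned away from the C1–C10 bridge.
- Anomeric carbons (10, 12, 14) and C15 in 12–17 are left unmarked because they are mixtures that are fixed or removed later. C3 in 13–15 is drawn as the equatorial-methyl epimer and is planarized again in step 11.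

**Route**

Step 1
Reactants: 1 2-methylfuran; 2 maleic anhydride
Product: 3 racemic exo-4-methyl-3a,4,7,7a-tetrahydro-4,7-epoxyisobenzofuran-1,3-dione
Conditions: Et2O, rt, 48 h; crystallization
Reagents that add atoms: none
Why: Thermodynamically controlled Diels–Alder cycloaddition of a furan should give the crystalline exo adduct, which fixes the cis relationship between the future C9 carbon on C10 and the C11 oxygen (bridge oxygen and anhydride on the same face).

Step 2
Reactants: 3 racemic exo Diels–Alder adduct
Product: 4 racemic exo-4-methylhexahydro-4,7-epoxyisobenzofuran-1,3-dione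
Conditions: H2 (1 atm), Pd/C, EtOAc, rt
Reagents that add atoms: none
Why: Catalytic hydrogenation of the strained disubstituted alkene removes the retro-Diels–Alder pathway without touching a stereocenter.

Step 3
Reactants: 4 racemic saturated anhydride
Product: 5 exo,exo-3-(methoxycarbonyl)-1-methyl-7-oxabicyclo[2.2.1]heptane-2-carboxylic acid (single enantiomer)
Conditions: MeOH (10 equiv), (DHQD)2AQN (15 mol %), Et2O, −20 °C; separation from the regioisomeric hemiester formed from the antipode
Reagents that add atoms: methanol, CO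
Why: Cinchona-alkaloid-catalysed alcoholysis of a cyclic anhydride, run as a parallel kinetic resolution, should direct methanol to the carbonyl remote from the methyl-bearing bridgehead in one enantiomer only, so the absolute configuration of C10 and C11 is fixed here.

Step 4
Reactants: 5 hemiester
Product: 7 exo-4-methylhexahydro-4,7-epoxyisobenzofuran-1(3H)-one (lactone carbonyl on the carbon next to the H-bearing bridgehead), via hydroxy ester 6 (not isolated)
Conditions: BH3·SMe2 (1.5 equiv), THF, 0 °C to rt; aq. work-up; then TsOH (cat.), toluene, 60 °C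
Reagents that add atoms: none
Why: Borane reduces the carboxylic acid chemoselectively beside the methyl ester and the cis hydroxy ester should lactonize, which leaves C1–H as the only acidic hydrogen, next to the bridge oxygen on C14.

Step 5
Reactants: 7 bridged lactone
Product: 8 4-hydroxy-4-methyl-3a,4,5,6-tetrahydroisobenzofuran-1(3H)-one (hydroxyl cis to the lactone CH2)
Conditions: LiN(SiMe3)2 (1.1 equiv), THF, −78 °C; AcOH quench at −78 °C
Reagents that add atoms: none
Why: E1cB β-elimination of the lactone enolate opens the oxygen bridge (known for 7-oxanorbornane esters) and should give the C1=C14 alkylidene lactone and the free tertiary C11 alcohol with C10 and C11 untouched.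

Step 6
Reactants: 8 hydroxy alkylidene lactone
Product: 9 4-(benzyloxy)-4-methyl-3a,4,5,6-tetrahydroisobenzofuran-1(3H)-one
Conditions: 2-benzyloxy-1-methylpyridinium triflate (2 equiv), MgO, PhCF3, 83 °C
Reagents that add atoms: 2-benzyloxy-1-methylpyridinium triflate, C[n+]1ccccc1OCc1ccccc1.[O-]S(=O)(=O)C(F)(F)F
Why: Benzyl transfer from the pyridinium salt etherifies the hindered tertiary alcohol under neutral conditions, which avoids base-induced isomerization of the alkylidene lactone.

Step 7
Reactants: 9 benzyl ether lactone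
Product: 10 4-(benzyloxy)-4-methyl-1,3,3a,4,5,6-hexahydroisobenzofuran-1-ol (lactol; anomers)
Conditions: i-Bu2AlH (1.1 equiv), CH2Cl2, −78 °C; Rochelle salt work-up
Reagents that add atoms: none
Why: Half-reduction of the lactone should stop at the lactol, a masked form of the C2 enal carrying the C9 hydroxyl.

Step 8
Reactants: 10 lactol; 11 methyl 3-oxopentanoate
Product: 13 trans-fused ring A/ring B keto ester diol (methyl 6-(benzyloxy)-4-hydroxy-5-(hydroxymethyl)-3,6-dimethyl-2-oxodecahydronaphthalene-1-carboxylate), via Michael adduct lactol 12 (not isolated)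
Conditions: KOt-Bu (10 mol %), THF, 0 °C to rt; then LiN(i-Pr)2 (3.3 equiv), −78 to −20 °C; aq. NH4Cl
Reagents that add atoms: none
Why: KOt-Bu equilibrates lactol 10 with its hydroxy-enal and the soft enolate of 11 adds to C14 (bond C14–C15), the aldehyde re-closing to lactol 12; LiN(i-Pr)2 then forms the 1,3-dianion of the β-keto ester, whose γ-carbon C3 adds to the C2 aldehyde released from the lactolate (bond C2–C3). The closest known reaction type is the base-mediated Michael–aldol (3+3) cyclohexannulation of β-keto esters with enals, combined with the γ-selective aldol of β-keto ester dianions. Ring B (C1–C2–C3–C16–C15–C14) closes by a 6-(enolendo)-exo-trig aldol through a lithium-chelated chair. C14 is set by attack anti to the C10 hydroxymethyl group, which allylic strain with the formyl group holds pseudoaxial; C1 is set under equilibrating conditions by cis-lactol formation with the C9 hydroxyl and then held by the trans ring fusion; C2 receives an equatorial hydroxyl from the chelated chair. C3 and C15 stay enolizable and are fixed in steps 11 and 18. The step needs 1,4- over 1,2-addition and γ- over α-aldol closure: the stabilized monoanion secures the first, and in the dianion the α-carbon could only close a four-membered ring, so only C3 can reach C2.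

Step 9
Reactants: 13 keto ester diol
Product: 14 tricyclic lactol (C9 hemiacetal closed onto the C2 oxygen; anomers)
Conditions: TEMPO (20 mol %), PhI(OAc)2 (1.1 equiv), CH2Cl2, rt
Reagents that add atoms: none
Why: Nitroxyl-catalysed oxidation is selective for the primary C9 alcohol over the secondary C2 alcohol, and the aldehyde should be trapped by the C2 hydroxyl as the bicyclic lactol.

Step 10
Reactants: 14 tricyclic lactol
Product: 15 C9-(2-methylallyl) tetrahydrofuran keto ester
Conditions: (2-methylallyl)trimethylsilane (3 equiv), Me3SiOTf (20 mol %), CH2Cl2, −78 to −40 °C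
Reagents that add atoms: (2-methylallyl)trimethylsilane, CC(=C)C[Si](C)(C)C
Why: Hosomi–Sakurai-type C-glycosylation in which the cyclic oxocarbenium ion at C9 should be attacked on the convex face, anti to the adjacent quaternary C11, giving the 2,5-cis tetrahydrofuran with the C9 configuration of the target.

Step 11
Reactants: 15 tetrahydrofuran keto ester
Product: 17 C3-(but-3-enyl)-C15-methyl keto ester, via C3-butenyl keto ester lithium enolate 16 (not isolated)
Conditions: LiN(i-Pr)2 (2.3 equiv), THF/DMPU, −78 to 0 °C; 4-iodobut-1-ene (1.3 equiv), −78 to 0 °C; then MeI (3 equiv), rt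
Reagents that add atoms: 4-iodobut-1-ene, C=CCCI; iodomethane, CI
Why: Alkylation of the β-keto ester 1,3-dianion occurs regiospecifically at the γ-carbon C3 and should proceed by axial attack on the face of H1 (C15 is planar in the dianion and the ring oxygen on C2 is equatorial), so the butenyl chain enters axial and the methyl stays equatorial as in the target, after which the remaining monoanion is C-methylated at C15.

Step 12
Reactants: 17 disubstituted keto ester
Product: 18 diene ketone (C15 methyl equatorial; 15-epi relative to the target)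
Conditions: LiCl (5 equiv), H2O (2 equiv), DMSO, 150 °C
Reagents that add atoms: none
Why: Krapcho dealkoxycarbonylation of the α,α-disubstituted β-keto methyl ester should leave the ketone with an equilibrated equatorial C15 methyl, which is corrected in step 18.

Step 13
Reactants: 18 diene ketone
Product: 19 Z-oxonene ketone (C6=C7)
Conditions: second-generation Hoveyda–Grubbs catalyst [RuCl2(H2IMes)(=CH-C6H4-2-O-i-Pr)] (10 mol %), toluene (2 mM), 80 °C
Reagents that add atoms: none
Why: Ring-closing metathesis of the two terminal alkenes held cis on the tetrahydrofuran (precedented for this oxabicyclo[6.2.1] system) should close the nine-membered ring, whose size enforces the Z trisubstituted alkene.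

Step 14
Reactants: 19 Z-oxonene ketone
Product: 20 6,7-epoxide
Conditions: mCPBA (1.2 equiv), NaHCO3, CH2Cl2, 0 °C
Reagents that add atoms: 3-chloroperbenzoic acid, OOC(=O)c1cccc(Cl)c1
Why: Prilezhaev epoxidation of the electron-rich trisubstituted alkene should occur on its peripheral face, which sets C7 (this C–O bond is kept), while the hindered C16 ketone reacts far more slowly with the peracid.

Step 15
Reactants: 20 epoxide
Product: 21 C6-methoxy C7-hydroxy ketone
Conditions: NaOMe (5 equiv), MeOH, 70 °C (sealed tube)
Reagents that add atoms: methanol (delivered as sodium methoxide), CO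
Why: Base-mediated epoxide opening in which methoxide should attack the less substituted C6 in SN2 fashion with inversion, giving the trans C6-OMe/C7-OH pair of the target, while the quaternary C3 excludes β-elimination of the ring oxygen.

Step 16
Reactants: 21 methoxy alcohol
Product: 22 C7 triethylsilyl ether
Conditions: Et3SiOTf (1.5 equiv), 2,6-lutidine, CH2Cl2, −78 to 0 °C
Reagents that add atoms: triethylsilyl trifluoromethanesulfonate, CC[Si](CC)(CC)OS(=O)(=O)C(F)(F)F
Why: Silylation of the only free (tertiary) hydroxyl with a silyl triflate masks C7-OH so that C11 can later be acetylated selectively.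

Step 17
Reactants: 22 silyl ether ketone
Product: 23 seven-membered lactone (15-epi)
Conditions: mCPBA (3 equiv), NaHCO3, CH2Cl2, 0 °C to rt
Reagents that add atoms: 3-chloroperbenzoic acid, OOC(=O)c1cccc(Cl)c1
Why: Baeyer–Villiger oxidation inserts one oxygen between C16 and the quaternary C3, which should migrate in preference to the secondary C15 and with retention, turning ring B into the lactone.

Step 18
Reactants: 23 15-epi lactone
Product: 25 lactone of natural C15 configuration (C11 benzyl ether; C7 triethylsilyl ether), via lithium lactone enolate 24 (not isolated)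
Conditions: LiN(i-Pr)2 (1.5 equiv), THF, −78 to −40 °C; then 2,6-di-tert-butyl-4-methylphenol (3 equiv), −78 °C; aq. NH4Cl
Reagents that add atoms: none
Why: Deprotonation and kinetic protonation of the lactone enolate by a bulky phenol should deliver hydrogen to C15 from the less hindered face (that of H14, away from the axial C4 methylene and H1), which inverts C15 to the configuration of the target.

Step 19
Reactants: 25 benzyl ether lactone
Product: 26 C11 tertiary alcohol
Conditions: H2 (1 atm), Pd(OH)2/C, EtOAc, rt
Reagents that add atoms: none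
Why: Hydrogenolysis cleaves the benzyl ether; no alkene remains and the silyl ether and lactone are inert.

Step 20
Reactants: 26 C11 alcohol
Product: 27 C11 acetate (C7 triethylsilyl ether)
Conditions: Ac2O (10 equiv), DMAP (2 equiv), Et3N, CH2Cl2, 40 °C
Reagents that add atoms: acetic anhydride, CC(=O)OC(C)=O
Why: DMAP-catalysed acylation of the only free hydroxyl installs the tertiary acetate.

Step 21
Reactants: 27 silyl ether acetate
Product: 28 target CNP0238771.1
Conditions: HF·pyridine, THF, 0 °C to rt
Reagents that add atoms: none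
Why: Fluoride-mediated desilylation frees the C7 tertiary alcohol without touching the acetate or the lactone.

**Compound list**
1 | 2-methylfuran | Cc1ccco1 | starting material
2 | maleic anhydride | O=C1OC(=O)C=C1 | starting material
3 | rac-exo-4-methyl-3a,4,7,7a-tetrahydro-4,7-epoxyisobenzofuran-1,3-dione | C[C@]12C=C[C@H](O1)[C@@H]1C(=O)OC(=O)[C@@H]12 | intermediate
4 | rac-exo-4-methylhexahydro-4,7-epoxyisobenzofuran-1,3-dione | C[C@]12CC[C@H](O1)[C@@H]1C(=O)OC(=O)[C@@H]12 | intermediate
5 | exo,exo-3-(methoxycarbonyl)-1-methyl-7-oxabicyclo[2.2.1]heptane-2-carboxylic acid | C[C@]12CC[C@H](O1)[C@H](C(=O)OC)[C@@H]2C(=O)O | intermediate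
6 | methyl exo,exo-3-(hydroxymethyl)-4-methyl-7-oxabicyclo[2.2.1]heptane-2-carboxylate | C[C@]12CC[C@H](O1)[C@H](C(=O)OC)[C@@H]2CO | intermediate
7 | exo-4-methylhexahydro-4,7-epoxyisobenzofuran-1(3H)-one | C[C@]12CC[C@H](O1)[C@@H]1C(=O)OC[C@@H]12 | intermediate
8 | 4-hydroxy-4-methyl-3a,4,5,6-tetrahydroisobenzofuran-1(3H)-one (OH cis to the lactone CH2) | C[C@@]1(O)CCC=C2C(=O)OC[C@H]12 | intermediate
9 | 4-(benzyloxy)-4-methyl-3a,4,5,6-tetrahydroisobenzofuran-1(3H)-one | C[C@@]1(OCc3ccccc3)CCC=C2C(=O)OC[C@H]12 | intermediate
10 | 4-(benzyloxy)-4-methyl-1,3,3a,4,5,6-hexahydroisobenzofuran-1-ol (lactol) | C[C@@]1(OCc3ccccc3)CCC=C2C(O)OC[C@H]12 | intermediate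
11 | methyl 3-oxopentanoate | CCC(=O)CC(=O)OC | starting material
12 | methyl 2-[4-(benzyloxy)-1-hydroxy-4-methyloctahydroisobenzofuran-7-yl]-3-oxopentanoate (Michael adduct, lactol form) | CCC(=O)C(C(=O)OC)[C@@H]1CC[C@@](C)(OCc3ccccc3)[C@H]2COC(O)[C@@H]12 | intermediate
13 | methyl 6-(benzyloxy)-4-hydroxy-5-(hydroxymethyl)-3,6-dimethyl-2-oxodecahydronaphthalene-1-carboxylate (trans-fused rings A/B) | C[C@H]1C(=O)C(C(=O)OC)[C@@H]2CC[C@@](C)(OCc3ccccc3)[C@@H](CO)[C@H]2[C@@H]1O | intermediate
14 | tricyclic lactol (C9 hemiacetal bridging to the C2 oxygen) | C[C@H]1C(=O)C(C(=O)OC)[C@@H]2CC[C@@](C)(OCc3ccccc3)[C@@H]4[C@H]2[C@@H]1OC4O | intermediate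
15 | C9-(2-methylallyl) tetrahydrofuran keto ester | C[C@H]1C(=O)C(C(=O)OC)[C@@H]2CC[C@@](C)(OCc3ccccc3)[C@@H]4[C@H]2[C@@H]1O[C@H]4CC(C)=C | intermediate
16 | C3-(but-3-enyl) keto ester (present as its lithium enolate; drawn neutral) | C=CCC[C@]1(C)C(=O)C(C(=O)OC)[C@@H]2CC[C@@](C)(OCc3ccccc3)[C@@H]4[C@H]2[C@@H]1O[C@H]4CC(C)=C | intermediate
17 | C3-(but-3-enyl)-C15-methyl keto ester | C=CCC[C@]1(C)C(=O)C(C)(C(=O)OC)[C@@H]2CC[C@@](C)(OCc3ccccc3)[C@@H]4[C@H]2[C@@H]1O[C@H]4CC(C)=C | intermediate
18 | diene ketone (15-epi) | C=CCC[C@]1(C)C(=O)[C@@H](C)[C@@H]2CC[C@@](C)(OCc3ccccc3)[C@@H]4[C@H]2[C@@H]1O[C@H]4CC(C)=C | intermediate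
19 | Z-oxonene ketone | C/C1=C/CC[C@]2(C)C(=O)[C@@H](C)[C@@H]3CC[C@@](C)(OCc5ccccc5)[C@@H]4[C@H]3[C@@H]2O[C@H]4C1 | intermediate
20 | 6,7-epoxide | C[C@]12O[C@H]1CC[C@]3(C)C(=O)[C@@H](C)[C@@H]4CC[C@@](C)(OCc6ccccc6)[C@@H]5[C@H]4[C@@H]3O[C@H]5C2 | intermediate
21 | C6-methoxy C7-hydroxy ketone | CO[C@@H]1CC[C@]2(C)C(=O)[C@@H](C)[C@@H]3CC[C@@](C)(OCc5ccccc5)[C@@H]4[C@H]3[C@@H]2O[C@H]4C[C@@]1(C)O | intermediate
22 | C7 triethylsilyl ether ketone | CO[C@@H]1CC[C@]2(C)C(=O)[C@@H](C)[C@@H]3CC[C@@](C)(OCc5ccccc5)[C@@H]4[C@H]3[C@@H]2O[C@H]4C[C@@]1(C)O[Si](CC)(CC)CC | intermediate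
23 | seven-membered lactone, 15-epi | CO[C@@H]1CC[C@]2(C)OC(=O)[C@@H](C)[C@@H]3CC[C@@](C)(OCc5ccccc5)[C@@H]4[C@H]3[C@@H]2O[C@H]4C[C@@]1(C)O[Si](CC)(CC)CC | intermediate
24 | lithium lactone enolate | CO[C@@H]1CC[C@]2(C)OC([O-])=C(C)[C@@H]3CC[C@@](C)(OCc5ccccc5)[C@@H]4[C@H]3[C@@H]2O[C@H]4C[C@@]1(C)O[Si](CC)(CC)CC.[Li+] | intermediate
25 | lactone with natural C15 (C11 benzyl ether, C7 triethylsilyl ether) | CO[C@@H]1CC[C@]2(C)OC(=O)[C@H](C)[C@@H]3CC[C@@](C)(OCc5ccccc5)[C@@H]4[C@H]3[C@@H]2O[C@H]4C[C@@]1(C)O[Si](CC)(CC)CC | intermediate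
26 | C11 alcohol (C7 triethylsilyl ether) | CO[C@@H]1CC[C@]2(C)OC(=O)[C@H](C)[C@@H]3CC[C@@](C)(O)[C@@H]4[C@H]3[C@@H]2O[C@H]4C[C@@]1(C)O[Si](CC)(CC)CC | intermediate
27 | C11 acetate (C7 triethylsilyl ether) | CO[C@@H]1CC[C@]2(C)OC(=O)[C@H](C)[C@@H]3CC[C@@](C)(OC(C)=O)[C@@H]4[C@H]3[C@@H]2O[C@H]4C[C@@]1(C)O[Si](CC)(CC)CC | intermediate
28 | CNP0238771.1 | CO[C@@H]1CC[C@]2(C)OC(=O)[C@H](C)[C@@H]3CC[C@@](C)(OC(C)=O)[C@@H]4[C@H]3[C@@H]2O[C@H]4C[C@@]1(C)O | target

**Totals**
Total step count: 21. Longest linear sequence: 21 steps (1/2 → 28); 11 and all reagents are commercial.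

**Steps most likely to fail**

Step 8 (key step). The second bond may not close in the same pot: proton shuffling between the γ-enolate and the more acidic C15–H, or enolization of the aldehyde once the lactolate opens, would leave the Michael adduct uncyclized. The fallback sets out from 10 and blocks C15 from the start. Methyl 2-methyl-3-oxopentanoate under NaOMe (cat.) in MeOH should undergo the classical alkoxide-catalysed Michael–aldol annulation of an α-substituted β-keto ester, because only the ethyl side can then enolize, giving the C15-methyl keto ester diol F1. TEMPO/PhI(OAc)2 oxidation as in step 9 should give the C15-methyl lactol F2, and (2-methylallyl)trimethylsilane with Me3SiOTf as in step 10 the C15-methyl tetrahydrofuran keto ester F3. Treatment with LiN(i-Pr)2 and 4-iodobut-1-ene alkylates C3, now the only enolizable position, and the route is rejoined at 17.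

Step 11. C-alkylation at the hindered γ-carbon may be outrun by E2 loss of HI from the homoallylic iodide or by β-elimination that opens the tetrahydrofuran. The fallback sets out from 15 and uses the far more reactive allyl bromide. Dianion allylation followed by MeI should give the C3-allyl C15-methyl keto ester F4, and Krapcho dealkoxycarbonylation the C3-allyl ketone F5. Hydroboration of the monosubstituted alkene with disiamylborane and NaBO3 oxidation should give the primary alcohol F6, and Dess–Martin periodinane the aldehyde F7. Wittig methylenation with Ph3P=CH2 restores the butenyl chain and the route is rejoined at 18.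

Step 15 (with the facial course of step 14). Backside approach of methoxide to C6 inside the medium ring may be too slow, so that E2 opening to an allylic alcohol or transannular participation takes over. The fallback sets out from 19 and replaces the substitution by an oxidation–reduction inversion, in which every reagent approaches from the peripheral face. Upjohn dihydroxylation (OsO4 cat., NMO) should give the cis-diol F8 (C7 as in the target, C6 epimeric). Dess–Martin oxidation of the secondary alcohol should give the C6-keto C7-hydroxy compound F9. Chelation-assisted reduction with Zn(BH4)2, delivering hydride from the peripheral face and sparing the hindered C16 ketone, should give the trans-diol F10. Selective methylation of the secondary hydroxyl with MeOTf and 2,6-di-tert-butyl-4-methylpyridine rejoins the route at 21.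

**Further compounds**
F1 | step 8 | methyl 6-(benzyloxy)-4-hydroxy-5-(hydroxymethyl)-1,3,6-trimethyl-2-oxodecahydronaphthalene-1-carboxylate | C[C@H]1C(=O)C(C)(C(=O)OC)[C@@H]2CC[C@@](C)(OCc3ccccc3)[C@@H](CO)[C@H]2[C@@H]1O
F2 | step 8 | C15-methyl tricyclic lactol | C[C@H]1C(=O)C(C)(C(=O)OC)[C@@H]2CC[C@@](C)(OCc3ccccc3)[C@@H]4[C@H]2[C@@H]1OC4O
F3 | step 8 | C15-methyl C9-(2-methylallyl) tetrahydrofuran keto ester | C[C@H]1C(=O)C(C)(C(=O)OC)[C@@H]2CC[C@@](C)(OCc3ccccc3)[C@@H]4[C@H]2[C@@H]1O[C@H]4CC(C)=C
F4 | step 11 | C3-allyl C15-methyl keto ester | C=CC[C@]1(C)C(=O)C(C)(C(=O)OC)[C@@H]2CC[C@@](C)(OCc3ccccc3)[C@@H]4[C@H]2[C@@H]1O[C@H]4CC(C)=C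
F5 | step 11 | C3-allyl ketone (15-epi) | C=CC[C@]1(C)C(=O)[C@@H](C)[C@@H]2CC[C@@](C)(OCc3ccccc3)[C@@H]4[C@H]2[C@@H]1O[C@H]4CC(C)=C
F6 | step 11 | C3-(3-hydroxypropyl) ketone | OCCC[C@]1(C)C(=O)[C@@H](C)[C@@H]2CC[C@@](C)(OCc3ccccc3)[C@@H]4[C@H]2[C@@H]1O[C@H]4CC(C)=C
F7 | step 11 | C3-(3-oxopropyl) ketone | O=CCC[C@]1(C)C(=O)[C@@H](C)[C@@H]2CC[C@@](C)(OCc3ccccc3)[C@@H]4[C@H]2[C@@H]1O[C@H]4CC(C)=C
F8 | step 15 | C6,C7-cis-diol (6-epi) | O[C@H]1CC[C@]2(C)C(=O)[C@@H](C)[C@@H]3CC[C@@](C)(OCc5ccccc5)[C@@H]4[C@H]3[C@@H]2O[C@H]4C[C@@]1(C)O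
F9 | step 15 | C6-keto C7-hydroxy compound | O=C1CC[C@]2(C)C(=O)[C@@H](C)[C@@H]3CC[C@@](C)(OCc5ccccc5)[C@@H]4[C@H]3[C@@H]2O[C@H]4C[C@@]1(C)O
F10 | step 15 | C6,C7-trans-diol | O[C@@H]1CC[C@]2(C)C(=O)[C@@H](C)[C@@H]3CC[C@@](C)(OCc5ccccc5)[C@@H]4[C@H]3[C@@H]2O[C@H]4C[C@@]1(C)O
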